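The runs were generated by integration with made-up constants.

**The floor.** 5.00% is where we expect L to stop in Sunday's flask: the floor is one minus the charge of Q over the charge of L, the fraction left once each Q has made one X, with Q as limiting reagent. Wednesday's floor is 52.1%, and its last reading of L is 52.1%.

common to all: L 14 mM

| flask | Q | remark | time |
|---|---|---|---|
| Sunday's | 13.3 mM | the very flask that is asked about, followed so far |  |
| Wednesday's | 6.7 mM | run made earlier |  |
| flask | 13.3 mM |  | 10 min |

Sunday's run (percent of the L charged)

| time / s | L / % | X / % | E / % |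
|---|---|---|---|
| 10.0 | 38.1 | 60.1 | 1.5 |
| 20.0 | 34.2 | 64.1 | 1.6 |
| 30.0 | 31.6 | 67.0 | 1.4 |
| 60.0 | 26.1 | 73.5 | 1.2 |
| 120 | 18.1 | 81.2 | 1.1 |

Wednesday's run (percent of the L charged)

| time / min | L / % | X / % | E / % |
|---|---|---|---|
| 0.500 | 63.1 | 37.1 | 0.6 |
| 1.00 | 58.9 | 40.8 | 0.3 |
| 2.00 | 55.5 | 44.2 | 0 |
| 4.00 | 53.2 | 47.5 | 0.3 |
| 8.00 | 52.1 | 47.9 | 0 |

(readings scatter by 0.3 percentage points)

1. how much L there is at 10 min, in percent of the L charged
2. how much X there is at 10 min, in percent of the L charged
3. how much E there is at 10 min, in percent of the L charged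

**Two extremes.** Let the gap be L minus the floor; we read 21.1% at 60.0 s and 13.1% at 120 s. If the gap closes first-order whatever L is, its rate is 0.00794 s⁻¹, and L reaches 5.29% at 10 min. If the rate is proportional to gap times L, integration makes ln(L/gap) linear in time, and the same readings give 7.13%.

**Between them.** Wednesday's gap closes at a read 0.0117 s⁻¹, which is 1.47 times Sunday's, while L at the start of its window is 2.26 times Sunday's. We therefore take the rate to rise with L, but less than proportionally, and expect L at 10 min to lie between the two extremes.

**The result.** The forecast gives L 6%, X 93.6% and E 0.4%, holding that “L should level off near 5%”. The flask gives L 6.84%, X 93.0% and E 0.149%.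

    Q ⇌ D (K = 7.90, k = 0.170 s⁻¹)
    L + Q → X + Z (k = 35.0 M⁻¹ s⁻¹)
    Q → J (k = 6.00 × 10⁻⁵ s⁻¹)
    Q + X ⇌ E + Z (K = 0.830, k = 2.00 M⁻¹ s⁻¹)

**What remains.** At 10 min the asked flask's L stands 1.8 percentage points above its floor, between our two extremes and closer to the second; D in that flask then amounts to 1.50% of the L charged. At 100 min that flask's L is 5.04%. With 3.3 mM of Q, the floor is 76.4%, and that flask holds L at 76.4% after 10.0 min.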